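**Retrosynthetic overview**

- Feature: ring B (C1' carries the bridging CH2, C2' OH, C3' butanoyl, C4' OH, C5' CH3, C6' OCH3) has three oxygens in a 1,3,5 array. Only O6', flanked by the methyl carbon C5' and the CH2-bearing carbon C1', is methylated. O2', O4' and O6' are traced to a cyclobutenone alkoxy oxygen, a ketene oxygen and an ynol ether oxygen.
- Last disconnections: the four benzyl ethers (hydrogenolysis) and the C3'–butanoyl bond (Friedel–Crafts acylation at the only free carbon of ring B).
- Key disconnection: ring B is opened to 3-benzyloxycyclobutenone 9 and 1-methoxypropyne 12 (bonds C4'–C5' and C6'–C1', then ring closure C3'–C4').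
- Cyclobutenone 9 comes from vinylogous acid 7, and 7 from ring A Mannich base 4 and cyclobutane-1,3-dione by ortho-quinone methide alkylation (CH2–C1' bond). Mannich base 4 comes from 2-methylphloroglucinol by C-acylation.
- Ring order: ring A is carried from the start, the four-membered ring is brought in as the dione, and ring B is formed last in step 7. The target has no stereocentre.

Key step: step 7

Assumption: cyclobutane-1,3-dione (5) is taken as a purchasable, cold-stored building block; it reacts through its enol, 3-hydroxycyclobut-2-en-1-one.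

**Route**

Step 1
Reactants: 1 2-methylphloroglucinol; 2 pentanoyl chloride
Product: 3 1-(2,4,6-trihydroxy-3-methylphenyl)pentan-1-one
Conditions: AlCl3 (3 equiv), PhNO2–CH2Cl2, 0 °C to rt; aq. HCl work-up
Reagents that add atoms: none
Why: Friedel–Crafts C-acylation of the strongly activated phloroglucinol nucleus; the two free ring carbons are equivalent and the first acyl group deactivates the ring against a second acylation.

Step 2
Reactants: 3 1-(2,4,6-trihydroxy-3-methylphenyl)pentan-1-one
Product: 4 1-[3-[(dimethylamino)methyl]-2,4,6-trihydroxy-5-methylphenyl]pentan-1-one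
Conditions: CH2(NMe2)2 (1.2 equiv), 1,4-dioxane, rt
Reagents that add atoms: bis(dimethylamino)methane CN(C)CN(C)C
Why: Phenolic Mannich reaction; the acidic phenol protonates the aminal to an iminium ion, which attacks the only unsubstituted ring carbon.

Step 3
Reactants: 4 1-[3-[(dimethylamino)methyl]-2,4,6-trihydroxy-5-methylphenyl]pentan-1-one; 5 cyclobutane-1,3-dione
Product: 7 3-hydroxy-2-[(2,4,6-trihydroxy-3-methyl-5-pentanoylphenyl)methyl]cyclobut-2-en-1-one, via ortho-quinone methide 6 (not isolated)
Conditions: 5 (2.5 equiv), 1,4-dioxane, 80 °C, N2; dilute aq. HCl wash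
Reagents that add atoms: none
Why: Thermal loss of dimethylamine from the ortho-hydroxybenzylamine (assisted by protonation by the acidic dione) gives ortho-quinone methide 6, which takes up C2 of the enolized 1,3-dione in a Michael addition (ortho-quinone methide alkylation of a 1,3-dicarbonyl compound); 4 has no free ring carbon and so cannot self-condense.

Step 4
Reactants: 7 3-hydroxy-2-[(2,4,6-trihydroxy-3-methyl-5-pentanoylphenyl)methyl]cyclobut-2-en-1-one
Product: 8 3-(benzyloxy)-2-[(2,4,6-trihydroxy-3-methyl-5-pentanoylphenyl)methyl]cyclobut-2-en-1-one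
Conditions: BnOH (1.1 equiv), PPh3, DIAD, THF, 0 °C to rt
Reagents that add atoms: benzyl alcohol OCc1ccccc1
Why: Mitsunobu O-alkylation; the vinylogous acid is by far the most acidic hydroxyl and is engaged first, its enolate reacts at oxygen with the alkoxyphosphonium ion, and any phenol benzylated alongside is already on the way to 9.

Step 5
Reactants: 8 3-(benzyloxy)-2-[(2,4,6-trihydroxy-3-methyl-5-pentanoylphenyl)methyl]cyclobut-2-en-1-one
Product: 9 3-(benzyloxy)-2-[[2,4,6-tris(benzyloxy)-3-methyl-5-pentanoylphenyl]methyl]cyclobut-2-en-1-one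
Conditions: BnBr (4 equiv), K2CO3, DMF, rt to 45 °C
Reagents that add atoms: benzyl bromide BrCc1ccccc1
Why: Williamson ether synthesis on the three phenols in a polar aprotic solvent; the vinylogous ester has no acidic hydroxyl left, and a phenoxide adding to it would be expelled again in preference to benzyloxide, so only O-benzylation is expected.

Step 6
Reactants: 10 2-chloro-1,1-dimethoxyethane (chloroacetaldehyde dimethyl acetal)
Product: 12 1-methoxyprop-1-yne, via sodium methoxyethynide 11 (not isolated)
Conditions: NaNH2 (3 equiv), liquid NH3, −33 °C; then MeI, −33 °C; cold aqueous work-up, distillation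
Reagents that add atoms: iodomethane CI
Why: Two amide-induced eliminations (methanol, then HCl) and deprotonation give sodium methoxyethynide, which is C-methylated by iodomethane (acetylide alkylation in liquid ammonia); a methyl ynol ether cannot fragment by a retro-ene path on later heating.

Step 7
Reactants: 9 3-(benzyloxy)-2-[[2,4,6-tris(benzyloxy)-3-methyl-5-pentanoylphenyl]methyl]cyclobut-2-en-1-one; 12 1-methoxyprop-1-yne
Product: 17 1-[2,4,6-tris(benzyloxy)-3-[(2-benzyloxy-4-hydroxy-6-methoxy-5-methylphenyl)methyl]-5-methylphenyl]pentan-1-one, via vinylketene 13 (not isolated), via 4-vinylcyclobutenone 14 (not isolated), via dienylketene 15 (not isolated), via cyclohexadienone 16 (not isolated)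
Conditions: 12 (3 equiv), toluene, sealed tube, 80 °C then 130 °C
Reagents that add atoms: none
Why: Proposed new method: a 3-alkoxy-2-benzylcyclobutenone has not been shown as the four-carbon partner, but the cascade should follow the thermal benzannulation of cyclobutenones with alkoxyalkynes (Danheiser benzannulation), the closest known reaction type. Heating opens 9 by a four-electron electrocyclic reaction to vinylketene 13, whose ketene C=C adds 12 in a [2+2] cycloaddition (bonds C4'–C5' and C6'–C1') to give 14, and a second four-electron opening gives dienylketene 15. Ring B then closes by a thermal six-electron disrotatory electrocyclization of 15 (bond C3'–C4', between the ketene carbon and the terminal CH2) to dienone 16, which tautomerizes to the phenol. No stereocentre remains, because the quaternary carbon of 14 becomes an aromatic carbon. The step needs a regioselective [2+2] addition, secured by the polarized ynol ether, whose nucleophilic methyl-bearing carbon bonds to the electrophilic ketene carbonyl carbon so that OCH3 ends up between C5' and C1'; it also needs the ketenes to be spared from hydroxyl groups, secured by the benzylation of every ring A oxygen and by the excess of 12.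

Step 8
Reactants: 17 1-[2,4,6-tris(benzyloxy)-3-[(2-benzyloxy-4-hydroxy-6-methoxy-5-methylphenyl)methyl]-5-methylphenyl]pentan-1-one; 18 butanoyl chloride
Product: 19 1-[2,4,6-tris(benzyloxy)-3-[(2-benzyloxy-3-butanoyl-4-hydroxy-6-methoxy-5-methylphenyl)methyl]-5-methylphenyl]pentan-1-one
Conditions: 18 (1.2 equiv), TiCl4 (2 equiv), CH2Cl2, −40 to 0 °C; aq. HCl work-up
Reagents that add atoms: none
Why: Friedel–Crafts acylation delivered ortho to the free phenol through its titanium phenoxide, at the only unsubstituted carbon of ring B, which is activated by three oxygens; the methyl ether is not next to the new carbonyl and so escapes chelation-assisted dealkylation, and any benzyl ether lost here is removed in step 9 anyway.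

Step 9
Reactants: 19 1-[2,4,6-tris(benzyloxy)-3-[(2-benzyloxy-3-butanoyl-4-hydroxy-6-methoxy-5-methylphenyl)methyl]-5-methylphenyl]pentan-1-one
Product: 20 1-[3-[(3-butanoyl-2,4-dihydroxy-6-methoxy-5-methylphenyl)methyl]-2,4,6-trihydroxy-5-methylphenyl]pentan-1-one (CNP0210501.0)
Conditions: H2 (1 atm), 10% Pd/C, EtOAc–MeOH, rt
Reagents that add atoms: none
Why: Hydrogenolysis of the four aryl benzyl ethers over Pd/C; the hydrogen-bonded aryl ketones, the methyl ether and the diarylmethane link should not be reduced under these conditions.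

**Compound list**

1 | 2-methylphloroglucinol (2-methylbenzene-1,3,5-triol) | Cc1c(O)cc(O)cc1O | starting material
2 | pentanoyl chloride | CCCCC(=O)Cl | starting material
3 | 1-(2,4,6-trihydroxy-3-methylphenyl)pentan-1-one | CCCCC(=O)c1c(O)c(C)c(O)cc1O | intermediate
4 | 1-[3-[(dimethylamino)methyl]-2,4,6-trihydroxy-5-methylphenyl]pentan-1-one | CCCCC(=O)c1c(O)c(C)c(O)c(CN(C)C)c1O | intermediate
5 | cyclobutane-1,3-dione | O=C1CC(=O)C1 | starting material
6 | 3,5-dihydroxy-4-methyl-6-methylidene-2-pentanoylcyclohexa-2,4-dien-1-one (ortho-quinone methide) | CCCCC(=O)C1=C(O)C(C)=C(O)C(=C)C1=O | intermediate (not isolated)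
7 | 3-hydroxy-2-[(2,4,6-trihydroxy-3-methyl-5-pentanoylphenyl)methyl]cyclobut-2-en-1-one | CCCCC(=O)c1c(O)c(C)c(O)c(CC2=C(O)CC2=O)c1O | intermediate
8 | 3-(benzyloxy)-2-[(2,4,6-trihydroxy-3-methyl-5-pentanoylphenyl)methyl]cyclobut-2-en-1-one | CCCCC(=O)c1c(O)c(C)c(O)c(CC2=C(OCc3ccccc3)CC2=O)c1O | intermediate
9 | 3-(benzyloxy)-2-[[2,4,6-tris(benzyloxy)-3-methyl-5-pentanoylphenyl]methyl]cyclobut-2-en-1-one | CCCCC(=O)c1c(OCc2ccccc2)c(C)c(OCc2ccccc2)c(CC2=C(OCc3ccccc3)CC2=O)c1OCc1ccccc1 | intermediate
10 | 2-chloro-1,1-dimethoxyethane | COC(CCl)OC | starting material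
11 | sodium methoxyethynide | [Na+].[C-]#COC | intermediate (not isolated)
12 | 1-methoxyprop-1-yne | CC#COC | intermediate
13 | 3-(benzyloxy)-2-[[2,4,6-tris(benzyloxy)-3-methyl-5-pentanoylphenyl]methyl]buta-1,3-dien-1-one (vinylketene) | CCCCC(=O)c1c(OCc2ccccc2)c(C)c(OCc2ccccc2)c(CC(=C=O)C(=C)OCc2ccccc2)c1OCc1ccccc1 | intermediate (not isolated)
14 | 4-[1-(benzyloxy)ethenyl]-3-methoxy-2-methyl-4-[[2,4,6-tris(benzyloxy)-3-methyl-5-pentanoylphenyl]methyl]cyclobut-2-en-1-one (racemic) | CCCCC(=O)c1c(OCc2ccccc2)c(C)c(OCc2ccccc2)c(CC2(C(=C)OCc3ccccc3)C(=O)C(C)=C2OC)c1OCc1ccccc1 | intermediate (not isolated)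
15 | 5-(benzyloxy)-3-methoxy-2-methyl-4-[[2,4,6-tris(benzyloxy)-3-methyl-5-pentanoylphenyl]methyl]hexa-1,3,5-trien-1-one (dienylketene; ketene and benzyloxyvinyl groups cis across C3=C4) | CCCCC(=O)c1c(OCc2ccccc2)c(C)c(OCc2ccccc2)c(C/C(C(=C)OCc2ccccc2)=C(OC)/C(C)=C=O)c1OCc1ccccc1 | intermediate (not isolated)
16 | 5-(benzyloxy)-3-methoxy-2-methyl-4-[[2,4,6-tris(benzyloxy)-3-methyl-5-pentanoylphenyl]methyl]cyclohexa-2,4-dien-1-one | CCCCC(=O)c1c(OCc2ccccc2)c(C)c(OCc2ccccc2)c(CC2=C(OCc3ccccc3)CC(=O)C(C)=C2OC)c1OCc1ccccc1 | intermediate (not isolated)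
17 | 1-[2,4,6-tris(benzyloxy)-3-[(2-benzyloxy-4-hydroxy-6-methoxy-5-methylphenyl)methyl]-5-methylphenyl]pentan-1-one | CCCCC(=O)c1c(OCc2ccccc2)c(C)c(OCc2ccccc2)c(Cc2c(OCc3ccccc3)cc(O)c(C)c2OC)c1OCc1ccccc1 | intermediate
18 | butanoyl chloride | CCCC(=O)Cl | starting material
19 | 1-[2,4,6-tris(benzyloxy)-3-[(2-benzyloxy-3-butanoyl-4-hydroxy-6-methoxy-5-methylphenyl)methyl]-5-methylphenyl]pentan-1-one | CCCCC(=O)c1c(OCc2ccccc2)c(C)c(OCc2ccccc2)c(Cc2c(OCc3ccccc3)c(C(=O)CCC)c(O)c(C)c2OC)c1OCc1ccccc1 | intermediate
20 | 1-[3-[(3-butanoyl-2,4-dihydroxy-6-methoxy-5-methylphenyl)methyl]-2,4,6-trihydroxy-5-methylphenyl]pentan-1-one | CCCCC(=O)c1c(O)c(C)c(O)c(Cc2c(O)c(C(=O)CCC)c(O)c(C)c2OC)c1O | target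

**Step count**

Total: 9 steps. Longest linear sequence: 8 steps (1, 2, 3, 4, 5, 7, 8, 9); step 6 is a one-step side branch.

**Steps most likely to fail**

1. Step 7. The vinylogous ester character of 9 may raise the barrier of the first ring opening so far that thermal decomposition sets in before the cascade starts. The ketene intermediates may also be intercepted by the phenol already formed (aryl ester formation), and the volatile ynol ether may be lost. The fallback is known chemistry: it sets out from Mannich base 4 and gives up the benzannulation in favour of a preformed ring B. 2-Methylphloroglucinol 1 would be C-acylated with butanoyl chloride 18 (AlCl3, PhNO2–CH2Cl2) to 1-(2,4,6-trihydroxy-3-methylphenyl)butan-1-one F1. Its non-chelated hydroxyl para to the acyl group would then be methylated selectively (Me2SO4, 1 equiv, K2CO3, acetone) to 1-(2,6-dihydroxy-4-methoxy-3-methylphenyl)butan-1-one F2 (aspidinol). Heating 4 with F2 in 1,4-dioxane should release ortho-quinone methide 6, which alkylates the one free ring carbon of F2. The fallback comes back to the route at target 20, so steps 3 to 9 are bypassed.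

2. Step 3. The liberated dimethylamine may condense with the dione to an enaminone, the adduct may cyclodehydrate onto a neighbouring phenol, or a second quinone methide may add to 7. The fallback sets out from 3 and forms the same CH2–C bond by reduction instead of by amine elimination. Vilsmeier–Haack formylation of 3 (POCl3, DMF, then water) should give 2,4,6-trihydroxy-3-methyl-5-pentanoylbenzaldehyde F3. A three-component reductive alkylation of 5 with F3 and Hantzsch ester (L-proline cat., CH2Cl2, rt; Knoevenagel condensation, then transfer hydrogenation of the alkylidene dione) comes back to the route at 7.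

3. Step 8. The Lewis acid may cleave benzyl ethers with transfer of benzyl groups to carbon, the phenol may be O-acylated without migration, or the diarylmethane link may be split by acid. The fallback sets out from 17 and avoids strong Lewis acids. Magnesium-mediated ortho-formylation of the phenol (MgCl2, Et3N, paraformaldehyde, MeCN, reflux) should give 1-[2,4,6-tris(benzyloxy)-3-[(2-benzyloxy-3-formyl-4-hydroxy-6-methoxy-5-methylphenyl)methyl]-5-methylphenyl]pentan-1-one F4. Aldehyde-selective addition of n-PrTi(OiPr)3 (from n-PrMgCl and ClTi(OiPr)3, THF, −40 °C), which should leave the hindered ring A ketone alone, would give racemic 1-[2,4,6-tris(benzyloxy)-3-[[2-benzyloxy-4-hydroxy-3-(1-hydroxybutyl)-6-methoxy-5-methylphenyl]methyl]-5-methylphenyl]pentan-1-one F5. Oxidation of the benzylic alcohol (MnO2, CH2Cl2) removes the transient stereocentre and comes back to the route at 19.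

**Further compounds**

F1 | step 7 | 1-(2,4,6-trihydroxy-3-methylphenyl)butan-1-one | CCCC(=O)c1c(O)c(C)c(O)cc1O
F2 | step 7 | 1-(2,6-dihydroxy-4-methoxy-3-methylphenyl)butan-1-one (aspidinol) | CCCC(=O)c1c(O)cc(OC)c(C)c1O
F3 | step 3 | 2,4,6-trihydroxy-3-methyl-5-pentanoylbenzaldehyde | CCCCC(=O)c1c(O)c(C)c(O)c(C=O)c1O
F4 | step 8 | 1-[2,4,6-tris(benzyloxy)-3-[(2-benzyloxy-3-formyl-4-hydroxy-6-methoxy-5-methylphenyl)methyl]-5-methylphenyl]pentan-1-one | CCCCC(=O)c1c(OCc2ccccc2)c(C)c(OCc2ccccc2)c(Cc2c(OCc3ccccc3)c(C=O)c(O)c(C)c2OC)c1OCc1ccccc1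
F5 | step 8 | 1-[2,4,6-tris(benzyloxy)-3-[[2-benzyloxy-4-hydroxy-3-(1-hydroxybutyl)-6-methoxy-5-methylphenyl]methyl]-5-methylphenyl]pentan-1-one (racemic) | CCCCC(=O)c1c(OCc2ccccc2)c(C)c(OCc2ccccc2)c(Cc2c(OCc3ccccc3)c(C(O)CCC)c(O)c(C)c2OC)c1OCc1ccccc1
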